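**Plan**
1. Cuts: chromene C3=C4 (ring-closing metathesis) and O1–C2 (palladium allylic etherification of atranol); then cyclohexane C1–C6; then, in the lactone precursor, the bond from ring carbon C2 to the side chain (B-alkyl Suzuki) and the C1–C2 bond (Dieckmann).
2. Enabling feature: cyclohexane C1 with its OH and CH2OH is a glycolic acid α-carbon at a lower oxidation level, and C4–C5–C6 is an allyl unit. C4 sits next to the gem-dimethyl C3 and 1,5 to the CH2OH carbon, so an oxygen on C4 can be tied to that carbon as a δ-lactone (O, C=O, C1, C2, C3, C4). A [3,3] shift of its enolate then joins C1 to C6.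
3. Forward order: δ-lactone (aldol, Dieckmann, Suzuki, conjugate reduction, hydroxylation), then Ireland–Claisen ring contraction to the cyclohexene, alkene saturation and acid reduction, then the chromene last (aryl ether first, pyran ring second).
4. Stereochemistry: the lactone carbinol centre comes from a reagent-controlled aldol; ring C2 from substrate-controlled hydride addition; the quaternary C1 by chirality transfer from the carbinol centre in the [3,3] shift; chromene C2 from the chiral palladium ligand.

Key step: step 10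

Remark: atranol and (E)-3-methylpent-2-en-4-yn-1-ol are taken as purchasable; the sense of induction in step 1 is assigned by analogy with simple aldehydes, and the enantiomeric promoter would be used if a model run showed the opposite sense; in step 14 the ligand enantiomer that furnishes the (3S)-ether is the one used, to be chosen by analogy with geranyl methyl carbonate, with the sense checked in a model run.

Lactone positions below use pyran-2-one numbering (O1, C2 carbonyl, C3, C4, C5 gem-dimethyl, C6 vinyl carbinol).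

**Step 1**
Reactants: 1 acrolein; 2 1-methoxy-2-methyl-1-(trimethylsilyloxy)prop-1-ene
Product: 3 methyl (3R)-3-hydroxy-2,2-dimethylpent-4-enoate
Conditions: N-tosyl-L-valine, BH3·THF, CH2Cl2, 0 °C → rt; then 1 and 2, −78 °C; pH 7 buffer, then 1 M HCl/THF
Reagents that add atoms: none
Why: Chiral oxazaborolidinone-promoted Mukaiyama aldol addition, in which the silyl ketene acetal attacks one face of the boron-bound aldehyde (1,2-addition) and so sets the carbinol centre (R, reagent control) next to the new gem-dimethyl quaternary carbon.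

**Step 2**
Reactants: 3 methyl (3R)-3-hydroxy-2,2-dimethylpent-4-enoate; 4 acetic anhydride
Product: 5 methyl (3R)-3-acetoxy-2,2-dimethylpent-4-enoate
Conditions: pyridine, DMAP (cat.), CH2Cl2, 0 °C → rt
Reagents that add atoms: none
Why: DMAP-catalysed acylation of the allylic alcohol brings in the two carbons that become cyclohexane C1 and the hydroxymethyl carbon, without touching the stereocentre.

**Step 3**
Reactants: 5 methyl (3R)-3-acetoxy-2,2-dimethylpent-4-enoate
Product: 6 (6R)-4-hydroxy-5,5-dimethyl-6-vinyl-5,6-dihydro-2H-pyran-2-one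
Conditions: LiN(SiMe3)2 (3 equiv), THF, −78 → 0 °C; 1 M HCl
Reagents that add atoms: none
Why: Intramolecular Claisen (Dieckmann-type) condensation of the acetate enolate onto the non-enolisable ester should close the six-membered β-keto lactone, held as its enolate until work-up; the carbinol centre has no acidic hydrogen and keeps its configuration.

**Step 4**
Reactants: 6 (6R)-4-hydroxy-5,5-dimethyl-6-vinyl-5,6-dihydro-2H-pyran-2-one
Product: 7 (6R)-5,5-dimethyl-2-oxo-6-vinyl-5,6-dihydro-2H-pyran-4-yl trifluoromethanesulfonate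
Conditions: Tf2O, Et3N, CH2Cl2, −78 °C
Reagents that add atoms: trifluoromethanesulfonic anhydride, O=S(=O)(OS(=O)(=O)C(F)(F)F)C(F)(F)F
Why: O-Sulfonylation of the vinylogous acid gives the enol triflate at C4, the site where the side chain is attached.

**Step 5**
Reactants: 8 (2E)-3-methylpent-2-en-4-yn-1-ol
Product: 9 (2E)-3-methylpent-2-en-4-yn-1-yl pivalate
Conditions: t-BuCOCl, pyridine, CH2Cl2, 0 °C → rt
Reagents that add atoms: pivaloyl chloride, CC(C)(C)C(Cl)=O
Why: Esterification; the pivalate has no α-hydrogen and ionises poorly with palladium, so it should survive the amide bases and the cross-coupling until LiAlH4 removes it in step 12.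

**Step 6**
Reactants: 9 (2E)-3-methylpent-2-en-4-yn-1-yl pivalate
Product: 10 (2E)-3-methylpenta-2,4-dien-1-yl pivalate
Conditions: H2 (1 atm), Pd/CaCO3 poisoned with Pb(OAc)2, quinoline, EtOAc, rt
Reagents that add atoms: none
Why: Partial hydrogenation of the terminal alkyne on poisoned palladium should stop at the vinyl group and leave the E trisubstituted alkene intact.

**Step 7**
Reactants: 10 (2E)-3-methylpenta-2,4-dien-1-yl pivalate; 7 (6R)-5,5-dimethyl-2-oxo-6-vinyl-5,6-dihydro-2H-pyran-4-yl trifluoromethanesulfonate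
Product: 12 (2E)-5-[(6R)-5,5-dimethyl-2-oxo-6-vinyl-5,6-dihydro-2H-pyran-4-yl]-3-methylpent-2-en-1-yl pivalate, via alkylborane 11 (not isolated)
Conditions: 9-BBN, THF, 0 °C → rt; then 7, Pd(dppf)Cl2 (5 mol %), AsPh3, Cs2CO3, DMF/H2O, rt
Reagents that add atoms: none
Why: Anti-Markovnikov hydroboration of the terminal vinyl group by 9-BBN, then B-alkyl Suzuki–Miyaura coupling with the enol triflate, which should add to zerovalent palladium far faster than either allylic ester C–O bond at room temperature; no stereocentre is formed.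

**Step 8**
Reactants: 12 (2E)-5-[(6R)-5,5-dimethyl-2-oxo-6-vinyl-5,6-dihydro-2H-pyran-4-yl]-3-methylpent-2-en-1-yl pivalate
Product: 13 (2E)-5-[(4R,6R)-5,5-dimethyl-2-oxo-6-vinyltetrahydro-2H-pyran-4-yl]-3-methylpent-2-en-1-yl pivalate
Conditions: Cu(OAc)2·H2O (5 mol %), 1,2-bis(diphenylphosphino)benzene, (HMe2Si)2O, t-BuOH, toluene, rt
Reagents that add atoms: none
Why: Copper hydride 1,4-reduction, in which hydride should add axially to C4 of the half-chair with equatorial vinyl, on the face away from the pseudoaxial C5 methyl, so that the side chain ends equatorial and cis to the vinyl group (4R); isolated alkenes and the pivalate are left alone.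

**Step 9**
Reactants: 13 (2E)-5-[(4R,6R)-5,5-dimethyl-2-oxo-6-vinyltetrahydro-2H-pyran-4-yl]-3-methylpent-2-en-1-yl pivalate
Product: 14 (2E)-5-[(3R,4S,6R)-3-hydroxy-5,5-dimethyl-2-oxo-6-vinyltetrahydro-2H-pyran-4-yl]-3-methylpent-2-en-1-yl pivalate
Conditions: KN(SiMe3)2, THF, −78 °C; 2-(phenylsulfonyl)-3-phenyloxaziridine, −78 °C; sat. aq. NH4Cl
Reagents that add atoms: 2-(phenylsulfonyl)-3-phenyloxaziridine, O=S(=O)(c1ccccc1)N1OC1c1ccccc1
Why: Electrophilic hydroxylation of the potassium lactone enolate by the N-sulfonyloxaziridine; the new C3 centre (expected trans to the C4 side chain) does not matter because it becomes sp2 in step 10.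

**Step 10**
Reactants: 14 (2E)-5-[(3R,4S,6R)-3-hydroxy-5,5-dimethyl-2-oxo-6-vinyltetrahydro-2H-pyran-4-yl]-3-methylpent-2-en-1-yl pivalate
Product: 17 (1R,6S)-1-hydroxy-5,5-dimethyl-6-[(3E)-3-methyl-5-(pivaloyloxy)pent-3-en-1-yl]cyclohex-3-ene-1-carboxylic acid, via cyclic bis-silyl ketene acetal 15 (not isolated), via rearranged silyl ester 16 (not isolated)
Conditions: Me3SiCl/Et3N (6 equiv), THF, −78 °C; LiN(i-Pr)2 (2.5 equiv), −78 → 0 °C; toluene, 110 °C; 1 M HCl, THF, rt
Reagents that add atoms: none
Why: The alkoxide and the lactone enolate are both silylated, and the cyclic O-silyl ketene acetal 15 undergoes a concerted suprafacial [3,3]-sigmatropic shift (Ireland–Claisen rearrangement) in which the allylic C6–O1 bond breaks while the vinyl terminus bonds to C3, contracting the lactone to the carbocycle. The closest known reaction type is the ester-enolate Claisen ring contraction of 6-vinyl δ-lactone silyl ketene acetals to cyclohex-3-ene-1-carboxylic acids. The cyclohexene ring is closed by this pericyclic event through the only geometry the ring allows, a boat-like six-centre transition state with the vinyl group bridging over the ketene acetal (a bicyclo[2.2.2]octane-like array), not by a polar ring closure. The new quaternary centre (C1 of 17) is controlled by the lactone carbinol centre C6: the C–C bond can form only on the ring face that carries the vinyl group, and because the C4 side chain sits on that same face, the silyloxy group ends cis and the carboxyl trans to the side chain (1R,6S, as in the target), while the C3 configuration of 14 is erased in 15. The step needs enolisation at C3 only, secured because C3–H is the single acidic C–H (the pivalate has no α-hydrogen), and it needs the shift to outrun loss of the ketene acetal, secured by the internal Me3SiCl quench and the electron-rich, fully oxygenated ketene acetal.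

**Step 11**
Reactants: 17 (1R,6S)-1-hydroxy-5,5-dimethyl-6-[(3E)-3-methyl-5-(pivaloyloxy)pent-3-en-1-yl]cyclohex-3-ene-1-carboxylic acid
Product: 18 (1R,2S)-1-hydroxy-3,3-dimethyl-2-[(3E)-3-methyl-5-(pivaloyloxy)pent-3-en-1-yl]cyclohexane-1-carboxylic acid
Conditions: H2 (1 atm), RhCl(PPh3)3 (5 mol %), benzene/EtOH, rt
Reagents that add atoms: none
Why: Homogeneous hydrogenation with the rhodium chloride–phosphine complex should reduce the cis-disubstituted ring alkene much faster than the trisubstituted side-chain alkene, and it forms no stereocentre.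

**Step 12**
Reactants: 18 (1R,2S)-1-hydroxy-3,3-dimethyl-2-[(3E)-3-methyl-5-(pivaloyloxy)pent-3-en-1-yl]cyclohexane-1-carboxylic acid
Product: 19 (1R,2S)-1-(hydroxymethyl)-2-[(3E)-5-hydroxy-3-methylpent-3-en-1-yl]-3,3-dimethylcyclohexan-1-ol
Conditions: LiAlH4, THF, 0 °C → reflux; aq. NaOH work-up
Reagents that add atoms: none
Why: Hydride reduction of the carboxylic acid to the primary alcohol and reductive cleavage of the pivalate in one operation; both stereocentres are untouched.

**Step 13**
Reactants: 19 (1R,2S)-1-(hydroxymethyl)-2-[(3E)-5-hydroxy-3-methylpent-3-en-1-yl]-3,3-dimethylcyclohexan-1-ol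
Product: 20 (2E)-5-[(1S,2R)-2-hydroxy-2-(hydroxymethyl)-6,6-dimethylcyclohexyl]-3-methylpent-2-en-1-yl methyl carbonate
Conditions: MeOCOCl (1.1 equiv), pyridine, CH2Cl2, −40 → −20 °C
Reagents that add atoms: methyl chloroformate, COC(=O)Cl
Why: Chemoselective carbonate formation at the unhindered allylic primary alcohol; the neopentyl-type primary alcohol next to the quaternary carbinol and the tertiary alcohol should react much more slowly at low temperature.

**Step 14**
Reactants: 20 (2E)-5-[(1S,2R)-2-hydroxy-2-(hydroxymethyl)-6,6-dimethylcyclohexyl]-3-methylpent-2-en-1-yl methyl carbonate; 21 2,6-dihydroxy-4-methylbenzaldehyde (atranol)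
Product: 22 2-hydroxy-6-{[(3S)-5-[(1S,2R)-2-hydroxy-2-(hydroxymethyl)-6,6-dimethylcyclohexyl]-3-methylpent-1-en-3-yl]oxy}-4-methylbenzaldehyde
Conditions: 21 (2 equiv), Pd2(dba)3·CHCl3 (2.5 mol %), trans-N,N'-bis[2-(diphenylphosphino)benzoyl]cyclohexane-1,2-diamine (7.5 mol %, its handedness selected to give the (3S)-ether 22), CH2Cl2, rt
Reagents that add atoms: none
Why: Palladium-catalysed asymmetric allylic etherification (Tsuji–Trost type), in which ionisation of the carbonate gives a 1,1-disubstituted π-allyl complex that the phenoxide attacks at the more substituted terminus inside the chiral pocket of the diphosphine, so the tertiary ether centre (S) is set by the ligand, independent of the remote ring stereocentres.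

**Step 15**
Reactants: 22 2-hydroxy-6-{[(3S)-5-[(1S,2R)-2-hydroxy-2-(hydroxymethyl)-6,6-dimethylcyclohexyl]-3-methylpent-1-en-3-yl]oxy}-4-methylbenzaldehyde
Product: 23 3-{[(3S)-5-[(1S,2R)-2-hydroxy-2-(hydroxymethyl)-6,6-dimethylcyclohexyl]-3-methylpent-1-en-3-yl]oxy}-5-methyl-2-vinylphenol
Conditions: Ph3PCH3Br (6 equiv), KOt-Bu (6 equiv), THF, 0 °C → rt
Reagents that add atoms: methyltriphenylphosphonium bromide, C[P+](c1ccccc1)(c1ccccc1)c1ccccc1.[Br-]
Why: Wittig methylenation of the salicylaldehyde-type aldehyde with excess ylide, which tolerates the free hydroxyl groups as their potassium salts and touches no stereocentre.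

**Step 16**
Reactants: 23 3-{[(3S)-5-[(1S,2R)-2-hydroxy-2-(hydroxymethyl)-6,6-dimethylcyclohexyl]-3-methylpent-1-en-3-yl]oxy}-5-methyl-2-vinylphenol
Product: 24 (1R,2S)-1-(hydroxymethyl)-2-{2-[(2S)-5-hydroxy-2,7-dimethyl-2H-chromen-2-yl]ethyl}-3,3-dimethylcyclohexan-1-ol
Conditions: second-generation Grubbs catalyst RuCl2(=CHPh)(PCy3)(H2IMes) (5 mol %), CH2Cl2, 40 °C
Reagents that add atoms: none
Why: Ring-closing metathesis of the styrene with the vinyl group on the quaternary ether carbon closes the six-membered 2H-pyran ring with loss of ethene; the C–O bond set in step 14 is not broken, so C2 keeps the S configuration.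

**Compound list**
1 | acrolein (prop-2-enal) | C=CC=O | starting material
2 | 1-methoxy-2-methyl-1-(trimethylsilyloxy)prop-1-ene | COC(O[Si](C)(C)C)=C(C)C | starting material
3 | methyl (3R)-3-hydroxy-2,2-dimethylpent-4-enoate | COC(=O)C(C)(C)[C@H](O)C=C | intermediate
4 | acetic anhydride | CC(=O)OC(C)=O | starting material
5 | methyl (3R)-3-acetoxy-2,2-dimethylpent-4-enoate | COC(=O)C(C)(C)[C@H](OC(C)=O)C=C | intermediate
6 | (6R)-4-hydroxy-5,5-dimethyl-6-vinyl-5,6-dihydro-2H-pyran-2-one | O=C1C=C(O)C(C)(C)[C@@H](C=C)O1 | intermediate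
7 | (6R)-5,5-dimethyl-2-oxo-6-vinyl-5,6-dihydro-2H-pyran-4-yl trifluoromethanesulfonate | O=C1C=C(OS(=O)(=O)C(F)(F)F)C(C)(C)[C@@H](C=C)O1 | intermediate
8 | (2E)-3-methylpent-2-en-4-yn-1-ol | C#C/C(C)=C/CO | starting material
9 | (2E)-3-methylpent-2-en-4-yn-1-yl pivalate | C#C/C(C)=C/COC(=O)C(C)(C)C | intermediate
10 | (2E)-3-methylpenta-2,4-dien-1-yl pivalate | C=C/C(C)=C/COC(=O)C(C)(C)C | intermediate
11 | (2E)-5-(9-borabicyclo[3.3.1]nonan-9-yl)-3-methylpent-2-en-1-yl pivalate | CC(C)(C)C(=O)OC/C=C(C)/CCB1C2CCCC1CCC2 | intermediate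
12 | (2E)-5-[(6R)-5,5-dimethyl-2-oxo-6-vinyl-5,6-dihydro-2H-pyran-4-yl]-3-methylpent-2-en-1-yl pivalate | CC(C)(C)C(=O)OC/C=C(C)/CCC1=CC(=O)O[C@H](C=C)C1(C)C | intermediate
13 | (2E)-5-[(4R,6R)-5,5-dimethyl-2-oxo-6-vinyltetrahydro-2H-pyran-4-yl]-3-methylpent-2-en-1-yl pivalate | CC(C)(C)C(=O)OC/C=C(C)/CC[C@@H]1CC(=O)O[C@H](C=C)C1(C)C | intermediate
14 | (2E)-5-[(3R,4S,6R)-3-hydroxy-5,5-dimethyl-2-oxo-6-vinyltetrahydro-2H-pyran-4-yl]-3-methylpent-2-en-1-yl pivalate | CC(C)(C)C(=O)OC/C=C(C)/CC[C@@H]1[C@@H](O)C(=O)O[C@H](C=C)C1(C)C | intermediate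
15 | (2E)-5-[(4S,6R)-5,5-dimethyl-2,3-bis(trimethylsilyloxy)-6-vinyl-5,6-dihydro-4H-pyran-4-yl]-3-methylpent-2-en-1-yl pivalate | CC(C)(C)C(=O)OC/C=C(C)/CC[C@@H]1C(O[Si](C)(C)C)=C(O[Si](C)(C)C)O[C@H](C=C)C1(C)C | intermediate
16 | trimethylsilyl (1R,6S)-5,5-dimethyl-6-[(3E)-3-methyl-5-(pivaloyloxy)pent-3-en-1-yl]-1-(trimethylsilyloxy)cyclohex-3-ene-1-carboxylate | CC(C)(C)C(=O)OC/C=C(C)/CC[C@H]1C(C)(C)C=CC[C@]1(O[Si](C)(C)C)C(=O)O[Si](C)(C)C | intermediate
17 | (1R,6S)-1-hydroxy-5,5-dimethyl-6-[(3E)-3-methyl-5-(pivaloyloxy)pent-3-en-1-yl]cyclohex-3-ene-1-carboxylic acid | CC(C)(C)C(=O)OC/C=C(C)/CC[C@H]1C(C)(C)C=CC[C@]1(O)C(=O)O | intermediate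
18 | (1R,2S)-1-hydroxy-3,3-dimethyl-2-[(3E)-3-methyl-5-(pivaloyloxy)pent-3-en-1-yl]cyclohexane-1-carboxylic acid | CC(C)(C)C(=O)OC/C=C(C)/CC[C@H]1C(C)(C)CCC[C@]1(O)C(=O)O | intermediate
19 | (1R,2S)-1-(hydroxymethyl)-2-[(3E)-5-hydroxy-3-methylpent-3-en-1-yl]-3,3-dimethylcyclohexan-1-ol | OC/C=C(C)/CC[C@H]1C(C)(C)CCC[C@]1(O)CO | intermediate
20 | (2E)-5-[(1S,2R)-2-hydroxy-2-(hydroxymethyl)-6,6-dimethylcyclohexyl]-3-methylpent-2-en-1-yl methyl carbonate | COC(=O)OC/C=C(C)/CC[C@H]1C(C)(C)CCC[C@]1(O)CO | intermediate
21 | 2,6-dihydroxy-4-methylbenzaldehyde (atranol) | Cc1cc(O)c(C=O)c(O)c1 | starting material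
22 | 2-hydroxy-6-{[(3S)-5-[(1S,2R)-2-hydroxy-2-(hydroxymethyl)-6,6-dimethylcyclohexyl]-3-methylpent-1-en-3-yl]oxy}-4-methylbenzaldehyde | Cc1cc(O)c(C=O)c(c1)O[C@@](C)(CC[C@H]1C(C)(C)CCC[C@]1(O)CO)C=C | intermediate
23 | 3-{[(3S)-5-[(1S,2R)-2-hydroxy-2-(hydroxymethyl)-6,6-dimethylcyclohexyl]-3-methylpent-1-en-3-yl]oxy}-5-methyl-2-vinylphenol | Cc1cc(O)c(C=C)c(c1)O[C@@](C)(CC[C@H]1C(C)(C)CCC[C@]1(O)CO)C=C | intermediate
24 | (1R,2S)-1-(hydroxymethyl)-2-{2-[(2S)-5-hydroxy-2,7-dimethyl-2H-chromen-2-yl]ethyl}-3,3-dimethylcyclohexan-1-ol | Cc1cc(O)c2c(c1)O[C@@](C)(CC[C@H]1C(C)(C)CCC[C@]1(O)CO)C=C2 | target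

**Totals**
Total step count: 16. Longest linear sequence: 14 steps (steps 1–4 and 7–16); steps 5–6 form the side-chain branch.

**Steps most likely to fail**

Step 8. Hydride transfer to the β-carbon next to the quaternary C5 may be slow, and facial discrimination may then be lost, giving both C4 epimers. Fallback (thermodynamic instead of kinetic control): the C4 mixture is carried through step 9 to 14, and the C3 carbinol is oxidised with Dess–Martin periodinane to the α-keto lactone F1. In F1, C4 is α to a ketone and should equilibrate through the enol (DBU cat.) to the isomer with side chain and vinyl both equatorial. Reduction of the ketone with NaBH4 (MeOH, −78 °C) returns to 14, whose C3 configuration is irrelevant.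

Step 10. The fully substituted α-silyloxy ketene acetal may desilylate or fragment before the strained boat transition state is reached. Fallback (quaternary carbinol built by carbonyl addition, setting out from 13 and returning at 19):
- Lactone 13, whose trisubstituted ketene acetal is the directly precedented class, is rearranged under the same Ireland–Claisen protocol to the cyclohexene acid F2.
- The ring alkene is hydrogenated with RhCl(PPh3)3 to the saturated acid F3.
- The acid dianion (LiN(i-Pr)2, 2.2 equiv) is oxygenated with O2/P(OEt)3 to the α-hydroxy acid F4 (either C1 epimer serves), which Pb(OAc)4 cleaves to the ketone F5.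
- Dimethylsulfoxonium methylide (Me3S(O)I, NaH, DMSO; Corey–Chaykovsky) should deliver CH2 equatorially, away from the syn-axial C3 methyl, to give the spiro-epoxide F6 with oxygen cis to the side chain.
- KOH in aqueous DMSO opens the epoxide at CH2 and cleaves the pivalate to give triol 19.

Step 14. The phenoxide may attack the unsubstituted allyl terminus (linear ether), facial control may erode through syn/anti interconversion of the π-allyl complex, the tertiary hydroxyl may capture the complex as a six-membered cyclic ether, or atranol may be allylated twice. Fallback (metal-free chromene annulation, setting out from 19 and returning at 24): the allylic alcohol of 19 is oxidised with MnO2 to the enal F7, which is condensed with orcinol (ethylenediammonium diacetate, toluene, 110 °C). C-Alkylation between the two hydroxyls, dehydration to the ortho-quinone methide and oxa-6π electrocyclisation should give 24 together with its C2 epimer. The two are diastereomers, because the carbocycle is enantiopure, and would be separated by preparative HPLC.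

**Further compounds**
F1 | step 8 | (2E)-5-[(4S,6R)-5,5-dimethyl-2,3-dioxo-6-vinyltetrahydro-2H-pyran-4-yl]-3-methylpent-2-en-1-yl pivalate | CC(C)(C)C(=O)OC/C=C(C)/CC[C@@H]1C(=O)C(=O)O[C@H](C=C)C1(C)C
F2 | step 10 | (1S,6R)-5,5-dimethyl-6-[(3E)-3-methyl-5-(pivaloyloxy)pent-3-en-1-yl]cyclohex-3-ene-1-carboxylic acid | CC(C)(C)C(=O)OC/C=C(C)/CC[C@H]1C(C)(C)C=CC[C@@H]1C(=O)O
F3 | step 10 | (1S,2R)-3,3-dimethyl-2-[(3E)-3-methyl-5-(pivaloyloxy)pent-3-en-1-yl]cyclohexane-1-carboxylic acid | CC(C)(C)C(=O)OC/C=C(C)/CC[C@H]1C(C)(C)CCC[C@@H]1C(=O)O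
F4 | step 10 | (1S,2S)-1-hydroxy-3,3-dimethyl-2-[(3E)-3-methyl-5-(pivaloyloxy)pent-3-en-1-yl]cyclohexane-1-carboxylic acid (expected major epimer) | CC(C)(C)C(=O)OC/C=C(C)/CC[C@H]1C(C)(C)CCC[C@@]1(O)C(=O)O
F5 | step 10 | (2E)-5-[(1S)-2,2-dimethyl-6-oxocyclohexyl]-3-methylpent-2-en-1-yl pivalate | CC(C)(C)C(=O)OC/C=C(C)/CC[C@H]1C(C)(C)CCCC1=O
F6 | step 10 | (2E)-5-[(3R,4S)-5,5-dimethyl-1-oxaspiro[2.5]octan-4-yl]-3-methylpent-2-en-1-yl pivalate | CC(C)(C)C(=O)OC/C=C(C)/CC[C@H]1C(C)(C)CCC[C@]12CO2
F7 | step 14 | (2E)-5-[(1S,2R)-2-hydroxy-2-(hydroxymethyl)-6,6-dimethylcyclohexyl]-3-methylpent-2-enal | O=C/C=C(C)/CC[C@H]1C(C)(C)CCC[C@]1(O)CO
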